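**Retrosynthetic overview**

1. Target 19 is (13E)-3β-acetoxylabda-7,13-dien-15-oic acid. Its last C–C bond (C9–C10, ring B) comes from a proton-initiated cation–olefin closure of a monocyclic 3-acetoxy trienoate, which sets C10, C9 and the C7=C8 alkene from C5; C6–C16 are carried intact from methyl (2E,6E)-farnesoate.
2. Ring A is made first, by closing C2–C3: the samarium ketyl of the C3 aldehyde adds to the terminus C2 of a 2-substituted buta-1,3-diene (C2=C1–C10=C20) held on C5, and the same reduction turns the diene into the C1=C10 ring alkene and the C20 methyl.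
3. Feature that makes this possible: C3 is a non-enolisable neopentyl aldehyde (C4 gem-dimethyl) placed 1,6 to C2, and attack at C2 (6-endo, ring A) is the only mode that gives an allyl radical (C1–C10–C20); the C1=C10 alkene left behind is the masked C10 cation for ring B.
4. C5, the only stereocentre brought into the key step, and the C4–C5 bond come from an enantioselective iminium-catalysed Mukaiyama–Michael addition to an enal; the diene comes from α-methylenation and Wittig methylenation of the resulting aldehyde.
5. Order of ring formation: ring A (C2–C3), then ring B (C9–C10).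

Key step: step 10

Remark: atoms are numbered as in labdane (C1–C20) throughout; the facial sense of step 6 is assigned by analogy with other π-nucleophiles under the same imidazolidinone, and the enantiomeric catalyst would be used if it proved opposite.

**Route**

Step 1
Reactants: 1 methyl (2E,6E)-farnesoate
Product: 3 methyl (2E,6E)-10,11-epoxy-3,7,11-trimethyldodeca-2,6-dienoate (racemic epoxide), via bromohydrin 2 (not isolated)
Conditions: NBS, THF–H2O, 0 °C; then K2CO3, MeOH, rt
Reagents that add atoms: N-bromosuccinimide, O=C1CCC(=O)N1Br (bromine, in 2 only); water, O (hydroxyl oxygen of 2, epoxide oxygen of 3)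
Why: Electrophilic bromohydrin formation is selective for the terminal trisubstituted alkene (most electron-rich and least hindered, the C2=C3 alkene of the enoate being deactivated), and base closes the epoxide by intramolecular Williamson etherification; no stereocentre needs control because the epoxide carbons are excised or become the C5 aldehyde in step 2.

Step 2
Reactants: 3 racemic terminal epoxide
Product: 5 methyl (2E,6E)-3,7-dimethyl-10-oxodeca-2,6-dienoate, via diol 4 (not isolated)
Conditions: HIO4·2H2O, THF–Et2O, 0 °C to rt
Reagents that add atoms: water, O (enters diol 4 only and leaves with acetone)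
Why: Acid-promoted epoxide hydration followed by periodate glycol cleavage in the same flask removes the terminal three carbons as acetone and leaves the aldehyde carbon that becomes C5.

Step 3
Reactants: 5 trisnor aldehyde
Product: 6 methyl (2E,6E,10E)-3,7-dimethyl-12-oxododeca-2,6,10-trienoate
Conditions: Ph3P=CHCHO, toluene, 80 °C
Reagents that add atoms: (triphenylphosphoranylidene)acetaldehyde, O=CC=P(c1ccccc1)(c1ccccc1)c1ccccc1
Why: Wittig olefination with the stabilised formylmethylene ylide is (E)-selective and gives the enal whose β-carbon is C5 and whose α-carbon and carbonyl carbon become C10 and C1.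

Step 4
Reactants: 7 2-methylpropanoyl chloride; 8 ethanethiol
Product: 9 S-ethyl 2-methylpropanethioate
Conditions: Et3N, CH2Cl2, 0 °C to rt
Reagents that add atoms: none
Why: Nucleophilic acyl substitution of the acid chloride by the thiol gives the thioester that later serves as a C3 carbonyl reducible in the presence of the methyl ester.

Step 5
Reactants: 9 S-ethyl 2-methylpropanethioate
Product: 10 {[1-(ethylsulfanyl)-2-methylprop-1-en-1-yl]oxy}trimethylsilane
Conditions: LiN(i-Pr)2, THF, −78 °C; Me3SiCl
Reagents that add atoms: chlorotrimethylsilane, C[Si](C)(C)Cl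
Why: Enolisation of the thioester and O-silylation give the tetrasubstituted silyl ketene thioacetal (no enolate geometry to control) needed for the Mukaiyama–Michael addition.

Step 6
Reactants: 6 (E)-enal; 10 silyl ketene thioacetal
Product: 11 methyl (2E,6E,10R)-12-(ethylsulfanyl)-3,7,11,11-tetramethyl-12-oxo-10-(2-oxoethyl)dodeca-2,6-dienoate
Conditions: (2S,5S)-5-benzyl-2-tert-butyl-3-methylimidazolidin-4-one·CF3CO2H (20 mol %), CH2Cl2–i-PrOH, H2O (2 equiv), −60 °C
Reagents that add atoms: none
Why: Iminium-catalysed enantioselective Mukaiyama–Michael addition: the (E)-iminium ion of 6 is shielded on one face by the benzyl group, so the ketene thioacetal adds 1,4 to the open face, forming the C4–C5 bond with C5 set as (R) and bringing in the quaternary C4 and the future C3 carbonyl.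

Step 7
Reactants: 11 Michael adduct
Product: 13 methyl (2E,6E,10R)-12-(ethylsulfanyl)-3,7,11,11-tetramethyl-12-oxo-10-(3-oxoprop-1-en-2-yl)dodeca-2,6-dienoate, via Mannich base 12 (not isolated)
Conditions: [CH2=NMe2]I, Et3N, CH2Cl2, rt to 40 °C
Reagents that add atoms: dimethyl(methylidene)ammonium iodide, C=[N+](C)C.[I-] (CH2 and NMe2 in 12, CH2 in 13)
Why: Mannich reaction at the only enolisable carbon (C10) followed by β-elimination of dimethylamine (α-methylenation of an aldehyde) installs C20 as a methylidene group, and C5, being β to the aldehyde, is not epimerised.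

Step 8
Reactants: 13 α-methylene aldehyde
Product: 14 methyl (2E,6E,10R)-10-(buta-1,3-dien-2-yl)-12-(ethylsulfanyl)-3,7,11,11-tetramethyl-12-oxododeca-2,6-dienoate
Conditions: Ph3PCH3Br, KN(SiMe3)2, THF, −78 to 0 °C
Reagents that add atoms: methyltriphenylphosphonium bromide, C[P+](c1ccccc1)(c1ccccc1)c1ccccc1.[Br-]
Why: Wittig methylenation of the aldehyde, much faster at low temperature than attack on the hindered thioester or the enoate, converts C1=O into C1=C2 and completes the 2-substituted buta-1,3-diene.

Step 9
Reactants: 14 diene thioester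
Product: 15 methyl (2E,6E,10R)-10-(buta-1,3-dien-2-yl)-3,7,11,11-tetramethyl-12-oxododeca-2,6-dienoate
Conditions: i-Bu2AlH (1.1 equiv), CH2Cl2, −78 °C; aq. sodium potassium tartrate
Reagents that add atoms: none
Why: Partial reduction of the thioester through an aluminium hemithioacetal that is stable at −78 °C (thioesters are reduced faster than the conjugated β,β-disubstituted methyl ester) releases the C3 aldehyde on work-up.

Step 10
Reactants: 15 diene aldehyde
Product: 16 methyl (2E,6E)-9-[(1R,5S)-5-hydroxy-2,6,6-trimethylcyclohex-2-en-1-yl]-3,7-dimethylnona-2,6-dienoate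
Conditions: SmI2 (2.5 equiv), HMPA, t-BuOH (2 equiv), THF, −78 to 0 °C, slow addition of 15
Reagents that add atoms: none
Why: Proposed new method: SmI2 reduces the C3 aldehyde to a samarium ketyl whose carbon adds to the terminus C2 of the 2-substituted buta-1,3-diene; the allyl radical spread over C1–C10–C20 is reduced by a second SmI2 to an allylsamarium that t-BuOH protonates at C20, so ring A, the C3 carbinol, the C1=C10 alkene and the C20 methyl arise together (protonation at C1 instead would give an alkene that ionises to the same C10 cation in step 12). The closest known reaction types are the SmI2 ketyl–olefin cyclisation of aldehydes and the addition of carbon radicals to the termini of 1,3-dienes; what is new is their combination, a ketyl closing onto a diene in the endo sense. Ring A closes 6-endo-trig (C3 onto C2, with C1 and C2 inside the ring). The new stereocentre C3 is expected to be set in a cyclohexene-like transition state in which the C5 side chain and the bulky O–Sm(HMPA)n group are both pseudo-equatorial, which places O3 cis to the C5–C6 bond, that is (3S) from (5R). The step needs 6-endo rather than 5-exo closure and reaction at the diene rather than at the C8=C9 alkene or the enoate: attack at C2 gives an allyl radical whereas attack at the internal C1 gives an unstabilised primary radical and attack at C20 would be 5-endo, the isolated trisubstituted alkene is a much poorer ketyl acceptor and would need a larger ring, and the C4 gem-dimethyl group removes all enolisable hydrogens and favours ring closure.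

Step 11
Reactants: 16 ring A alcohol
Product: 17 methyl (2E,6E)-9-[(1R,5S)-5-acetoxy-2,6,6-trimethylcyclohex-2-en-1-yl]-3,7-dimethylnona-2,6-dienoate
Conditions: Ac2O, pyridine, DMAP (cat.), CH2Cl2, rt
Reagents that add atoms: acetic anhydride, CC(=O)OC(C)=O
Why: Nucleophile-catalysed acylation installs the acetate required in the target and keeps the C3 oxygen from capturing the C10 cation in step 12.

Step 12
Reactants: 17 ring A acetate
Product: 18 methyl (13E)-3β-acetoxylabda-7,13-dien-15-oate
Conditions: ClSO3H (5 equiv), 2-nitropropane, −78 °C; Et3N quench at −78 °C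
Reagents that add atoms: none
Why: Proton-initiated cation–olefin cyclisation of an α-cyclogeranyl-type triene (biomimetic 6-endo closure of ring B): protonation of C1=C10 at C1 gives the tertiary C10 cation, the (E)-C8=C9 alkene adds through a chair with the C5 chain equatorial so that the ring fusion is trans (C20 anti to H5) and the C9 side chain equatorial, and loss of a C7 proton gives the C7=C8 alkene, while the protonated enoate should stay out at −78 °C.

Step 13
Reactants: 18 bicyclic methyl ester
Product: 19 (13E)-3β-acetoxylabda-7,13-dien-15-oic acid (target)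
Conditions: LiI, pyridine, reflux; then 1 M HCl
Reagents that add atoms: none
Why: Nucleophilic ester dealkylation (SN2 attack of iodide on the O-methyl carbon) cleaves the methyl ester without touching the secondary acetate or any stereocentre.

**Compound list**

1 | methyl (2E,6E)-3,7,11-trimethyldodeca-2,6,10-trienoate (methyl (2E,6E)-farnesoate) | CC(C)=CCC/C(C)=C/CC/C(C)=C/C(=O)OC | starting material
2 | methyl (2E,6E)-10-bromo-11-hydroxy-3,7,11-trimethyldodeca-2,6-dienoate (racemic) | CC(C)(O)C(Br)CC/C(C)=C/CC/C(C)=C/C(=O)OC | intermediate (not isolated)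
3 | methyl (2E,6E)-10,11-epoxy-3,7,11-trimethyldodeca-2,6-dienoate (racemic) | CC1(C)OC1CC/C(C)=C/CC/C(C)=C/C(=O)OC | intermediate
4 | methyl (2E,6E)-10,11-dihydroxy-3,7,11-trimethyldodeca-2,6-dienoate (racemic) | CC(C)(O)C(O)CC/C(C)=C/CC/C(C)=C/C(=O)OC | intermediate (not isolated)
5 | methyl (2E,6E)-3,7-dimethyl-10-oxodeca-2,6-dienoate | O=CCC/C(C)=C/CC/C(C)=C/C(=O)OC | intermediate
6 | methyl (2E,6E,10E)-3,7-dimethyl-12-oxododeca-2,6,10-trienoate | O=C/C=C/CC/C(C)=C/CC/C(C)=C/C(=O)OC | intermediate
7 | 2-methylpropanoyl chloride | CC(C)C(Cl)=O | starting material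
8 | ethanethiol | CCS | starting material
9 | S-ethyl 2-methylpropanethioate | CCSC(=O)C(C)C | intermediate
10 | {[1-(ethylsulfanyl)-2-methylprop-1-en-1-yl]oxy}trimethylsilane | CCSC(O[Si](C)(C)C)=C(C)C | intermediate
11 | methyl (2E,6E,10R)-12-(ethylsulfanyl)-3,7,11,11-tetramethyl-12-oxo-10-(2-oxoethyl)dodeca-2,6-dienoate | CCSC(=O)C(C)(C)[C@@H](CC=O)CC/C(C)=C/CC/C(C)=C/C(=O)OC | intermediate
12 | methyl (2E,6E,10R)-10-[1-(dimethylamino)-3-oxopropan-2-yl]-12-(ethylsulfanyl)-3,7,11,11-tetramethyl-12-oxododeca-2,6-dienoate (Mannich base, both epimers at the new centre) | CCSC(=O)C(C)(C)[C@@H](C(CN(C)C)C=O)CC/C(C)=C/CC/C(C)=C/C(=O)OC | intermediate (not isolated)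
13 | methyl (2E,6E,10R)-12-(ethylsulfanyl)-3,7,11,11-tetramethyl-12-oxo-10-(3-oxoprop-1-en-2-yl)dodeca-2,6-dienoate | CCSC(=O)C(C)(C)[C@@H](C(=C)C=O)CC/C(C)=C/CC/C(C)=C/C(=O)OC | intermediate
14 | methyl (2E,6E,10R)-10-(buta-1,3-dien-2-yl)-12-(ethylsulfanyl)-3,7,11,11-tetramethyl-12-oxododeca-2,6-dienoate | CCSC(=O)C(C)(C)[C@@H](C(=C)C=C)CC/C(C)=C/CC/C(C)=C/C(=O)OC | intermediate
15 | methyl (2E,6E,10R)-10-(buta-1,3-dien-2-yl)-3,7,11,11-tetramethyl-12-oxododeca-2,6-dienoate | O=CC(C)(C)[C@@H](C(=C)C=C)CC/C(C)=C/CC/C(C)=C/C(=O)OC | intermediate
16 | methyl (2E,6E)-9-[(1R,5S)-5-hydroxy-2,6,6-trimethylcyclohex-2-en-1-yl]-3,7-dimethylnona-2,6-dienoate | COC(=O)/C=C(\C)CC/C=C(\C)CC[C@@H]1C(C)=CC[C@H](O)C1(C)C | intermediate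
17 | methyl (2E,6E)-9-[(1R,5S)-5-acetoxy-2,6,6-trimethylcyclohex-2-en-1-yl]-3,7-dimethylnona-2,6-dienoate | COC(=O)/C=C(\C)CC/C=C(\C)CC[C@@H]1C(C)=CC[C@H](OC(C)=O)C1(C)C | intermediate
18 | methyl (13E)-3β-acetoxylabda-7,13-dien-15-oate, (3S,5R,9S,10R) | CC(=O)O[C@H]1CC[C@]2(C)[C@@H](CC/C(C)=C/C(=O)OC)C(C)=CC[C@H]2C1(C)C | intermediate
19 | (13E)-3β-acetoxylabda-7,13-dien-15-oic acid, (3S,5R,9S,10R) | CC(=O)O[C@H]1CC[C@]2(C)[C@@H](CC/C(C)=C/C(=O)O)C(C)=CC[C@H]2C1(C)C | target

**Step count and risks**

Total step count: 13 (steps 4 and 5 prepare nucleophile 10 in a side branch).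
Longest linear sequence: 11 steps (steps 1, 2, 3 and 6 to 13) from methyl (2E,6E)-farnesoate.

Steps most likely to fail:

(1) Step 10, the proposed ketyl–diene closure. The hindered ketyl may be reduced to the primary alcohol or dimerise before it cyclises, it may close at the internal diene carbon C1, or facial control at C3 may be low. The fallback uses known chemistry and sets out from 14. Hydroboration of the monosubstituted arm of the diene with bis(3-methylbutan-2-yl)borane (THF, 0 °C) and oxidation with NaBO3·4H2O should give the homoallylic alcohol F1. I2, PPh3 and imidazole convert it into the primary iodide F2, and i-Bu2AlH at −78 °C reduces the thioester to the iodo aldehyde F3. A samarium Barbier cyclisation (SmI2, HMPA, THF, −78 °C), an established way to close six-membered carbinols from ω-iodo carbonyl compounds, forms the same C2–C3 bond and gives the methylidene cyclohexanol F4. Acetylation (Ac2O, pyridine, DMAP) gives the acetate F5, whose exocyclic C10=C20 alkene is protonated under the conditions of step 12 to the same C10 cation, so the route is rejoined at 18.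

(2) Step 6, the enantioselective Mukaiyama–Michael addition. The bulky tetrasubstituted ketene thioacetal may erode the facial selectivity of the iminium ion. The fallback replaces asymmetric catalysis by resolution and sets out from 6 and 10. The same addition run with an achiral iminium catalyst (pyrrolidinium trifluoroacetate, CH2Cl2–i-PrOH) gives the racemic adduct F6, whose enantiomers are separated by preparative chromatography on a chiral stationary phase; the (R)-enantiomer is 11.

(3) Step 12, the cationic closure of ring B. The C8 cation may lose a proton unselectively (from C17 or C9 instead of C7), be captured by the enoate, or the C10 cation may lose H5 and erode C5. The fallback sets out from 17 and separates ring closure from the placing of the alkene. Cyclisation with SnCl4 in CH2Cl2 at −78 °C and a cold amine quench, a milder protocol that should stop at the bicyclic stage, is taken to the exocyclic 8(17)-alkene F7. A hydrogen-atom-transfer isomerisation (Co(salen)Cl, PhSiH3, benzene, rt), which moves 1,1-disubstituted alkenes to the adjacent trisubstituted position and should take the unhindered C7–H rather than the C9–H next to the quaternary C10, then leads to 18.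

**Further compounds**

F1 | step 10 | methyl (2E,6E,10R)-12-(ethylsulfanyl)-10-(4-hydroxybut-1-en-2-yl)-3,7,11,11-tetramethyl-12-oxododeca-2,6-dienoate | CCSC(=O)C(C)(C)[C@@H](C(=C)CCO)CC/C(C)=C/CC/C(C)=C/C(=O)OC
F2 | step 10 | methyl (2E,6E,10R)-12-(ethylsulfanyl)-10-(4-iodobut-1-en-2-yl)-3,7,11,11-tetramethyl-12-oxododeca-2,6-dienoate | CCSC(=O)C(C)(C)[C@@H](C(=C)CCI)CC/C(C)=C/CC/C(C)=C/C(=O)OC
F3 | step 10 | methyl (2E,6E,10R)-10-(4-iodobut-1-en-2-yl)-3,7,11,11-tetramethyl-12-oxododeca-2,6-dienoate | O=CC(C)(C)[C@@H](C(=C)CCI)CC/C(C)=C/CC/C(C)=C/C(=O)OC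
F4 | step 10 | methyl (2E,6E)-9-[(1R,3S)-3-hydroxy-2,2-dimethyl-6-methylidenecyclohexyl]-3,7-dimethylnona-2,6-dienoate | COC(=O)/C=C(\C)CC/C=C(\C)CC[C@@H]1C(=C)CC[C@H](O)C1(C)C
F5 | step 10 | methyl (2E,6E)-9-[(1R,3S)-3-acetoxy-2,2-dimethyl-6-methylidenecyclohexyl]-3,7-dimethylnona-2,6-dienoate | COC(=O)/C=C(\C)CC/C=C(\C)CC[C@@H]1C(=C)CC[C@H](OC(C)=O)C1(C)C
F6 | step 6 | racemic methyl (2E,6E)-12-(ethylsulfanyl)-3,7,11,11-tetramethyl-12-oxo-10-(2-oxoethyl)dodeca-2,6-dienoate | CCSC(=O)C(C)(C)C(CC=O)CC/C(C)=C/CC/C(C)=C/C(=O)OC
F7 | step 12 | methyl (13E)-3β-acetoxylabda-8(17),13-dien-15-oate | CC(=O)O[C@H]1CC[C@]2(C)[C@@H](CC/C(C)=C/C(=O)OC)C(=C)CC[C@H]2C1(C)C
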